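## Structural features

The target is an isoflavanone: a chroman-4-one in which ring A (C4a–C8a) is fused to the pyranone ring C (O1, C2, C3, C4), and C3 carries ring B, a 2,4-dihydroxyphenyl group. Ring A bears a hydroxyl at C7 and a prenyl (3-methylbut-2-enyl) group at C6, and ring B bears a prenyl group at C5'. Both rings are therefore 5-prenylated 4-acylresorcinol units, each with its prenyl group ortho to a free phenol. The only stereocentre is C3, of (S) configuration (C4 > C2 > C1' > H). It has no stereogenic neighbour, but it is benzylic and alpha to the C4 ketone, so it epimerises through the enol under base and, more slowly, under acid. The other fragile elements are the two ortho-prenylphenol units, which cyclise to 2,2-dimethylchromans in acid and whose trisubstituted alkenes are the first sites attacked by electrophilic oxidants, and the three electron-rich phenols. The real difficulty is the order of events: C3 has to be set late, by reagent control, with two side-chain alkenes present, and must then survive side-chain completion and deprotection. The key step exploits the fact that O1–C2–C3–C4–C4a–C8a of ring C, at the isoflav-3-ene oxidation level, is the oxa-6π closure product of a ring A ortho-quinone methide (C8a=O, C4a=C4) carrying on C4 a 1-arylvinyl group (C3=C2, ring B on C3). The achiral C3=C4 alkene that results is the handle on which the C4 oxygen and the C3 hydrogen are then installed together.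

## Logic of the disconnections

**19 from 18.** The three phenolic O–H bonds (C7, C2', C4') are taken back to O–Si bonds. Free resorcinol-type phenols would not tolerate a dioxirane or a Lewis acid, so they are unmasked last. The gain is that every earlier intermediate is a neutral silyl ether. The forward step must use buffered fluoride, so that C3 is not deprotonated, and no strong acid, because of the ortho-prenylphenols.

**18 from 17.** The C=C bonds of both prenyl groups are cut, leaving terminal allyl groups. A trisubstituted prenyl alkene would compete with C3=C4 for an electrophilic oxidant, whereas a monosubstituted alkene does not. Both side chains can then be carried as inert three-carbon stubs. The forward step must be a neutral alkene exchange on both chains that leaves the enolisable ketone alone.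

**17 from 16.** The C3–H bond and the C4=O π bond are traced back to an oxirane by returning the hydrogen to C4 and reconnecting the oxygen to C3. This moves the only stereocentre off an enolisable carbon and onto a ring-fused epoxide whose configuration cannot drift. The forward step must ionise C3–O rather than C4–O and must not let the product enolise.

**16 from 15.** Both C–O bonds of the oxirane are cut, giving the achiral C3=C4 alkene. All stereochemical information is reduced to the choice of an alkene face by a chiral oxidant. The forward step needs face selectivity on a trisubstituted, doubly aryl-conjugated alkene and must ignore the two allyl groups.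

**15 from 5 and 12, through 14 and 13.** Ring C is opened at O1–C2 by a retro-oxa-6π step, which exposes 14; the C3–C4 bond is then cut, with 13 as the amine-bearing link. This is the strategic cut: it divides the molecule into two halves of equal size, each a 5-allylated 4-acylresorcinol derivative, and forms ring C with no stereochemical issue. The forward step needs a free hydroxyl only at C8a, a 1-arylvinyl group on boron, and thermal conditions that three aryl silyl ethers tolerate.

**5 from 3 and 4; 3 from 2; 2 from 1.** The bond between ring carbon C5 and the allyl CH2 is cut (tin on the allyl side, iodine on the ring side), then the O–Si bond at the 4-oxygen, then the C5–I bond. Each cut removes one substituent from a benzene ring whose directing effects place it. The forward steps need iodination at C5, mono-silylation of the unchelated hydroxyl, and a coupling that spares the ortho-hydroxy aldehyde.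

**12 from 11; 11 from 10; 10 from 9.** The B–O bonds to the diol are cut first, then the C–B bond back to a C–O triflate bond, then the enol C–O bond back to the methyl ketone. An unusual 1-arylvinylboron reagent is thus reduced to an acetophenone. The forward steps must form the vinyl triflate without silyl transfer from the neighbouring oxygen and must free the boronic acid without fluoride.

**9 from 8 and 4; 8 from 7; 7 from 6.** As in ring A, the aryl–allyl bond is cut (tin on the allyl side, bromine on the ring), then the two O–Si bonds, then the C–Br bond. The two halves share their chemistry and one tin reagent. The forward steps need bromination at C5 only and silylation of the chelated 2-hydroxyl as well as the 4-hydroxyl.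

## Other disconnections considered

**Alternative 1:** The cut is made at the two aryl–CH2 bonds of the prenyl groups (at C6 and at C5'). Both are traced to aryl prenyl ethers on the oxygens that become O1 and the 2'-hydroxyl, that is, to the bis(O-prenyl) deoxybenzoin A1.
- Forward step: heating A1 with Eu(fod)3 should trigger, in each ring, an aromatic Claisen shift to the free ortho carbon followed by a Cope shift to the para carbon. This would give the diprenyl deoxybenzoin A2 with both phenols released.
- In its favour: the prenyl groups arrive as prenyl groups, placed by the position of the ether oxygen. The halogenations, both Stille couplings, the metathesis and all tin are avoided. On atom economy and side-chain step count this alternative is the better one.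
- Against it here: each ring can stop at the ortho stage, since the ortho dienone can simply tautomerise to a 1,1-dimethylallyl phenol. The ortho carbon of ring A lies between two oxygens, and the sequence has to succeed in both rings of one molecule. The freed phenols also sit next to prenyl groups in hot Lewis-acidic medium, which invites chroman formation.
- What it leaves open: A2 still needs a one-carbon unit for C2, a ring closure, and a separate device for C3. C3 would be formed racemic and enolisable and could only be corrected afterwards, for example by a dynamic reduction and reoxidation, with the oxidation-sensitive prenyl groups already present.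
- Comparison: in mechanism, pericyclic C–C formation stands against palladium coupling, and both are dependable in simple cases. In structure, the chosen plan leaves an achiral C3=C4 alkene as a handle for asymmetric induction, which A2 does not offer. In step count, the two plans end close together once ring closure and the stereochemical correction are added.

**Alternative 2:** Ring A itself is disconnected. C5–C6 and C4a–C8a are cut by a retro-Diels–Alder/aromatisation transform and O1–C2 by a retro-oxa-Michael transform. This leads to the prenylated 1-methoxy-1,3-bis(trimethylsilyloxy)diene A3 and the ring B enynone A4.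
- Forward step: the diene should add to the alkyne of A4 with its nucleophilic terminus at the β-carbon. Loss of methanol and silyl groups would aromatise ring A, and the phenol released at C8a would add to the adjacent methylene to close ring C, giving racemic isoflavanone A5 in one flask.
- In its favour: three skeletal bonds and two rings form in one operation, the prenyl groups are present from the start, the ring A substitution pattern is written into the diene, and there is no halogenation, tin or metathesis. To the racemic skeleton this is the shortest plan considered and better than the chosen one.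
- Against it here: A4 carries two acceptor sites on one carbonyl. A silyl ketene acetal can add to the 1-arylvinyl ketone methylene in Mukaiyama–Michael fashion, and A4 can oligomerise through that site. A3 must come from γ-alkylation of an acetoacetate dianion and is moisture-sensitive. C3 arises by protonation after the oxa-Michael step and is racemic by construction.
- What it leaves open: the absolute configuration would need a dynamic reduction/reoxidation detour on A5 (two more steps), carried out with a free phenol and two prenyl alkenes in place.
- Comparison: the mechanism is a polar cycloaddition cascade rather than a condensation/electrocyclisation. Structurally it builds ring A where the chosen plan buys it. In step economy it wins up to A5 and loses that margin once the configuration has to be introduced.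

**Alternative 3:** C4 is treated as carbon monoxide. C4a–C4 and C4–C3 are cut together and O1–C2 is cut as a retro-oxa-Michael step. This gives the ring A ortho-bromophenol A6, CO and the ring B 1-arylvinylboronate A7.
- Forward step: a carbonylative Suzuki–Miyaura coupling under Pd(OAc)2 and di(1-adamantyl)-n-butylphosphine should assemble the 2-hydroxyaryl 1-arylvinyl ketone. Its phenoxide would close ring C on the methylene under the basic conditions, giving the racemic tris(triisopropylsilyl) isoflavanone A8.
- In its favour: the ring B partner is the same kind of reagent as 11, so fragment synthesis is equal in effort. C4 arrives as a ketone, so no epoxidation or rearrangement is needed and the position of the carbonyl is beyond doubt; this is a real advantage over step 12 of the chosen plan. No oxidant is used, so prenyl groups could be carried from the start and the metathesis saved.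
- Against it here: direct, non-carbonylative coupling competes on an electron-rich, ortho-oxygenated aryl bromide. The free phenol can capture the acylpalladium species intermolecularly. Palladium hydrides can shift the prenyl double bonds. The base required guarantees a racemic product.
- What it leaves open: the absolute configuration again requires a dynamic reduction and a reoxidation after the key step.
- Comparison: the mechanisms differ (three-component palladium catalysis against a metal-free, amine-catalysed condensation), but the fragments and the bonds formed around C4 are nearly the same. In steps it is shorter to the racemic skeleton and about equal to the enantioenriched one. The chosen plan is preferred because its key-step product is achiral and configurationally inert, so C3 is created once, by a chiral reagent, and never has to be corrected.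

Key step: step 10

Remark on the chemistry: halogenation of 1 and of 6 is assumed to occur at C5 (para to the chelated 2-hydroxyl, ortho to the 4-hydroxyl), the less hindered activated position. TBS = tert-butyldimethylsilyl. Positions follow isoflavanone numbering (O1, C2, C3, C4, C4a, C5–C8, C8a; primes on ring B).

## Route

Step 1
Reactants: 1 2,4-dihydroxybenzaldehyde
Product: 2 2,4-dihydroxy-5-iodobenzaldehyde
Conditions: ICl (1.05 equiv), AcOH, rt
Reagents that add atoms: iodine monochloride, ClI
Why: Electrophilic aromatic iodination of a ring activated by two hydroxyls; C5 should be preferred because C3 is flanked by both oxygens.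

Step 2
Reactants: 2 2,4-dihydroxy-5-iodobenzaldehyde
Product: 3 4-(TBSO)-2-hydroxy-5-iodobenzaldehyde
Conditions: TBSCl (1.05 equiv), imidazole (2 equiv), CH2Cl2, 0 °C
Reagents that add atoms: tert-butyldimethylsilyl chloride, CC(C)(C)[Si](C)(C)Cl
Why: Selective phenol silylation: the 2-hydroxyl is held in a hydrogen bond to the aldehyde and is less nucleophilic, so one equivalent of silyl chloride should take the 4-hydroxyl and leave the ortho phenol that the key step needs.

Step 3
Reactants: 3 4-(TBSO)-2-hydroxy-5-iodobenzaldehyde; 4 allyltributylstannane
Product: 5 5-allyl-4-(TBSO)-2-hydroxybenzaldehyde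
Conditions: Pd(PPh3)4 (5 mol%), toluene, 100 °C
Reagents that add atoms: none
Why: Stille cross-coupling of an aryl iodide with an allylstannane under zerovalent palladium; the neutral conditions tolerate the free phenol, the aldehyde and the aryl silyl ether, and stopping at full conversion limits allyl-to-propenyl isomerisation.

Step 4
Reactants: 6 2,4-dihydroxyacetophenone
Product: 7 5-bromo-2,4-dihydroxyacetophenone
Conditions: NBS (1.0 equiv), MeCN, 0 °C to rt
Reagents that add atoms: N-bromosuccinimide, O=C1CCC(=O)N1Br
Why: Electrophilic aromatic bromination with one equivalent of reagent; as in step 1, C5 is the less hindered of the two activated positions.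

Step 5
Reactants: 7 5-bromo-2,4-dihydroxyacetophenone
Product: 8 5-bromo-2,4-bis(TBSO)acetophenone
Conditions: TBSCl (2.6 equiv), imidazole (5 equiv), DMF, 40 °C
Reagents that add atoms: tert-butyldimethylsilyl chloride, CC(C)(C)[Si](C)(C)Cl
Why: Exhaustive phenol silylation; the chelated 2-hydroxyl reacts slowly, hence the excess, DMF and mild warming, and silyl chloride/imidazole is used rather than a silyl triflate so that the methyl ketone is not turned into a silyl enol ether.

Step 6
Reactants: 8 5-bromo-2,4-bis(TBSO)acetophenone; 4 allyltributylstannane
Product: 9 5-allyl-2,4-bis(TBSO)acetophenone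
Conditions: Pd(PPh3)4 (5 mol%), toluene, 110 °C
Reagents that add atoms: none
Why: Stille allylation of an aryl bromide; oxidative addition into the electron-rich, ortho-silyloxy bromide is slower than in step 3, hence the higher temperature, and no fluoride additive is used because it would cleave the aryl silyl ethers.

Step 7
Reactants: 9 5-allyl-2,4-bis(TBSO)acetophenone
Product: 10 1-[5-allyl-2,4-bis(TBSO)phenyl]vinyl trifluoromethanesulfonate
Conditions: KN(SiMe3)2 (1.1 equiv) added to 9 and PhNTf2 (1.15 equiv), THF, −78 °C
Reagents that add atoms: N-phenylbis(trifluoromethanesulfonimide), O=S(=O)(N(c1ccccc1)S(=O)(=O)C(F)(F)F)C(F)(F)F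
Why: Kinetic deprotonation of the methyl ketone and O-triflation of the potassium enolate give the 1-arylvinyl triflate; the base is added to ketone and triflimide together so that the enolate is trapped before silyl transfer from the neighbouring 2-silyloxy oxygen can occur.

Step 8
Reactants: 10 1-[5-allyl-2,4-bis(TBSO)phenyl]vinyl trifluoromethanesulfonate
Product: 11 2-{1-[5-allyl-2,4-bis(TBSO)phenyl]vinyl}-4,4,5,5-tetramethyl-1,3,2-dioxaborolane
Conditions: B2pin2 (1.2 equiv), PdCl2(dppf) (3 mol%), KOAc (3 equiv), 1,4-dioxane, 80 °C
Reagents that add atoms: bis(pinacolato)diboron, CC1(C)OB(B2OC(C)(C)C(C)(C)O2)OC1(C)C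
Why: Miyaura borylation of an alkenyl triflate; the weak base KOAc suppresses Suzuki homocoupling and spares the aryl silyl ethers, and the allyl group is too remote from the vinylpalladium centre for a Heck closure.

Step 9
Reactants: 11 2-{1-[5-allyl-2,4-bis(TBSO)phenyl]vinyl}-4,4,5,5-tetramethyl-1,3,2-dioxaborolane
Product: 12 1-[5-allyl-2,4-bis(TBSO)phenyl]vinylboronic acid
Conditions: NaIO4 (3 equiv), NH4OAc (3 equiv), acetone/H2O, rt
Reagents that add atoms: water, O
Why: Hydrolysis of the pinacol boronate is driven by periodate cleavage of the released pinacol in a near-neutral buffer; a trifluoroborate route is avoided because KHF2 would remove the aryl silyl ethers, and the acid is used promptly.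

Step 10
Reactants: 5 5-allyl-4-(TBSO)-2-hydroxybenzaldehyde; 12 1-[5-allyl-2,4-bis(TBSO)phenyl]vinylboronic acid
Product: 15 6,5'-diallyl-7,2',4'-tris(TBSO)isoflav-3-ene, via allylic dibenzylamine 13 (not isolated), via ortho-quinone methide 14 (not isolated)
Conditions: 12 (1.3 equiv), Bn2NH (0.4 equiv), 1,4-dioxane, 90 °C
Reagents that add atoms: none
Why: Dibenzylamine condenses with the aldehyde of 5 to an iminium ion while the ortho phenoxide binds the boron of 12 as a tetracoordinate boronate, and the 1-arylvinyl group then migrates intramolecularly from boron to the iminium carbon through its boron-bearing carbon, forming C4–C3 and giving 13 (Petasis borono-Mannich reaction). At 90 °C the ortho-hydroxybenzylic amine of 13 expels dibenzylamine, which re-enters the cycle, leaving the ortho-quinone methide 14 with its exocyclic alkene conjugated to the 1-arylvinyl unit. 14 is a 1-oxatriene (O=C8a–C4a=C4–C3=C2) that closes by thermal disrotatory oxa-6π electrocyclisation, forming O1–C2 and the six-membered ring C while ring A regains aromaticity, which makes the closure irreversible. The closest known reaction type is the amine-catalysed condensation of salicylaldehydes with alkenylboronic acids to 2H-chromenes, in which a 1-substituted vinylboronic acid is a less common but documented partner. No stereocentre is created and the product is achiral. The selectivity required is regiochemical: because C–C bond formation is ipso to boron, ring B must end on C3 and the unsubstituted methylene on C2, and because only the free C8a hydroxyl can anchor the boronate, the three silyl ethers and both allyl groups are spectators. The electron-releasing 7-silyloxy group makes the iminium ion a weaker electrophile, which is why a substantial amine loading and an excess of 12 are used.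

Step 11
Reactants: 15 6,5'-diallyl-7,2',4'-tris(TBSO)isoflav-3-ene
Product: 16 (3S,4R)-6,5'-diallyl-7,2',4'-tris(TBSO)-3,4-epoxyisoflavan
Conditions: D-fructose-derived Shi ketone (0.3 equiv), Oxone (2KHSO5·KHSO4·K2SO4), K2CO3, Bu4NHSO4, MeCN/CH2(OMe)2, aq. Na2B4O7 buffer (pH 10.5), 0 °C; crude epoxide used directly
Reagents that add atoms: potassium peroxymonosulfate (oxidant of Oxone), [K+].[O-]S(=O)(=O)OO
Why: Shi asymmetric epoxidation: the chiral dioxirane formed from the ketone and KHSO5 transfers oxygen through a spiro transition state, and by analogy with 1-arylcyclohexenes and (E)-α-alkylstilbenes the D-fructose-derived ketone should attack the face that gives the (3S,4R)-epoxide. Monosubstituted allyl alkenes are poor substrates for this dioxirane, so only the electron-rich trisubstituted C3=C4 bond should react, and the basic buffer protects the acid-labile epoxide.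

Step 12
Reactants: 16 (3S,4R)-6,5'-diallyl-7,2',4'-tris(TBSO)-3,4-epoxyisoflavan
Product: 17 (3S)-6,5'-diallyl-7,2',4'-tris(TBSO)isoflavan-4-one
Conditions: BF3·OEt2 (0.2 equiv), CH2Cl2, −78 °C; pH 7 phosphate buffer quench at −78 °C
Reagents that add atoms: none
Why: Meinwald rearrangement: Lewis-acid ionisation of the C3–O bond gives a tertiary cation stabilised by the 2',4'-dioxygenated ring B, and the C4 hydrogen, which lies anti to the departing oxygen, shifts suprafacially to C3 as C4 becomes the carbonyl. The hydrogen therefore enters C3 on the face opposite the epoxide oxygen, translating (3S,4R) into (3S); the ring aligns the C4–H bond, not the C4–C4a bond, with the empty orbital, so ring contraction is disfavoured. Low temperature and a cold neutral quench keep the new alpha-aryl ketone from enolising.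

Step 13
Reactants: 17 (3S)-6,5'-diallyl-7,2',4'-tris(TBSO)isoflavan-4-one
Product: 18 (3S)-6,5'-bis(3-methylbut-2-enyl)-7,2',4'-tris(TBSO)isoflavan-4-one
Conditions: 2-methyl-2-butene (large excess), second-generation Grubbs catalyst RuCl2(H2IMes)(PCy3)(=CHPh) (5 mol%), CH2Cl2, 40 °C, sealed tube
Reagents that add atoms: 2-methyl-2-butene, CC=C(C)C
Why: Olefin cross-metathesis of both terminal allyl groups with excess 2-methyl-2-butene converts each into a prenyl group with loss of propene; the ruthenium carbene is neutral, so the C3 stereocentre and the silyl ethers are untouched.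

Step 14
Reactants: 18 (3S)-6,5'-bis(3-methylbut-2-enyl)-7,2',4'-tris(TBSO)isoflavan-4-one
Product: 19 (3S)-3-[2,4-dihydroxy-5-(3-methylbut-2-enyl)phenyl]-7-hydroxy-6-(3-methylbut-2-enyl)chroman-4-one
Conditions: Bu4NF (3.3 equiv), AcOH (3.6 equiv), THF, 0 °C
Reagents that add atoms: none
Why: Fluoride cleavage of the three aryl silyl ethers; acetic acid buffers fluoride and the phenoxides so that C3 is not deprotonated, and no strong acid is present that could cyclise the ortho-prenylphenols to chromans. The (S) centre set in step 12 is carried through unchanged.

## Compound list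

1 | 2,4-dihydroxybenzaldehyde | O=Cc1ccc(O)cc1O | starting material
2 | 2,4-dihydroxy-5-iodobenzaldehyde | O=Cc1cc(I)c(O)cc1O | intermediate
3 | 4-(TBSO)-2-hydroxy-5-iodobenzaldehyde | O=Cc1cc(I)c(O[Si](C)(C)C(C)(C)C)cc1O | intermediate
4 | allyltributylstannane | C=CC[Sn](CCCC)(CCCC)CCCC | starting material
5 | 5-allyl-4-(TBSO)-2-hydroxybenzaldehyde | C=CCc1cc(C=O)c(O)cc1O[Si](C)(C)C(C)(C)C | intermediate
6 | 2,4-dihydroxyacetophenone | CC(=O)c1ccc(O)cc1O | starting material
7 | 5-bromo-2,4-dihydroxyacetophenone | CC(=O)c1cc(Br)c(O)cc1O | intermediate
8 | 5-bromo-2,4-bis(TBSO)acetophenone | CC(=O)c1cc(Br)c(O[Si](C)(C)C(C)(C)C)cc1O[Si](C)(C)C(C)(C)C | intermediate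
9 | 5-allyl-2,4-bis(TBSO)acetophenone | CC(=O)c1cc(CC=C)c(O[Si](C)(C)C(C)(C)C)cc1O[Si](C)(C)C(C)(C)C | intermediate
10 | 1-[5-allyl-2,4-bis(TBSO)phenyl]vinyl trifluoromethanesulfonate | C=C(OS(=O)(=O)C(F)(F)F)c1cc(CC=C)c(O[Si](C)(C)C(C)(C)C)cc1O[Si](C)(C)C(C)(C)C | intermediate
11 | 2-{1-[5-allyl-2,4-bis(TBSO)phenyl]vinyl}-4,4,5,5-tetramethyl-1,3,2-dioxaborolane | C=C(B1OC(C)(C)C(C)(C)O1)c1cc(CC=C)c(O[Si](C)(C)C(C)(C)C)cc1O[Si](C)(C)C(C)(C)C | intermediate
12 | 1-[5-allyl-2,4-bis(TBSO)phenyl]vinylboronic acid | C=C(B(O)O)c1cc(CC=C)c(O[Si](C)(C)C(C)(C)C)cc1O[Si](C)(C)C(C)(C)C | intermediate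
13 | allylic dibenzylamine formed in the flask: racemic 4-allyl-2-{2-[5-allyl-2,4-bis(TBSO)phenyl]-1-(dibenzylamino)prop-2-en-1-yl}-5-(TBSO)phenol | C=CCc1cc(C(N(Cc2ccccc2)Cc2ccccc2)C(=C)c2cc(CC=C)c(O[Si](C)(C)C(C)(C)C)cc2O[Si](C)(C)C(C)(C)C)c(O)cc1O[Si](C)(C)C(C)(C)C | intermediate
14 | ortho-quinone methide formed in the flask: (6Z)-4-allyl-6-{2-[5-allyl-2,4-bis(TBSO)phenyl]prop-2-en-1-ylidene}-3-(TBSO)cyclohexa-2,4-dien-1-one | O=C1C=C(O[Si](C)(C)C(C)(C)C)C(CC=C)=C/C1=C/C(=C)c1cc(CC=C)c(O[Si](C)(C)C(C)(C)C)cc1O[Si](C)(C)C(C)(C)C | intermediate
15 | 6,5'-diallyl-7,2',4'-tris(TBSO)isoflav-3-ene (achiral) | C=CCc1cc2c(cc1O[Si](C)(C)C(C)(C)C)OCC(c1cc(CC=C)c(O[Si](C)(C)C(C)(C)C)cc1O[Si](C)(C)C(C)(C)C)=C2 | intermediate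
16 | (3S,4R)-6,5'-diallyl-7,2',4'-tris(TBSO)-3,4-epoxyisoflavan | C=CCc1cc2c(cc1O[Si](C)(C)C(C)(C)C)OC[C@]3(c4cc(CC=C)c(O[Si](C)(C)C(C)(C)C)cc4O[Si](C)(C)C(C)(C)C)O[C@H]23 | intermediate
17 | (3S)-6,5'-diallyl-7,2',4'-tris(TBSO)isoflavan-4-one | C=CCc1cc2c(cc1O[Si](C)(C)C(C)(C)C)OC[C@H](c1cc(CC=C)c(O[Si](C)(C)C(C)(C)C)cc1O[Si](C)(C)C(C)(C)C)C2=O | intermediate
18 | (3S)-6,5'-bis(3-methylbut-2-enyl)-7,2',4'-tris(TBSO)isoflavan-4-one | CC(C)=CCc1cc2c(cc1O[Si](C)(C)C(C)(C)C)OC[C@H](c1cc(CC=C(C)C)c(O[Si](C)(C)C(C)(C)C)cc1O[Si](C)(C)C(C)(C)C)C2=O | intermediate
19 | (3S)-3-[2,4-dihydroxy-5-(3-methylbut-2-enyl)phenyl]-7-hydroxy-6-(3-methylbut-2-enyl)chroman-4-one | CC(C)=CCc1cc2c(cc1O)OC[C@H](c1cc(CC=C(C)C)c(O)cc1O)C2=O | target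

## Step count and least certain steps

Total step count: 14 (steps 1–3 to 5, steps 4–9 to 12, steps 10–14 in common).
Longest linear sequence: 11 steps (6 to 19 through steps 4–9 and 10–14).

**Step 10 (key step).** What may go wrong: slow C–C bond formation, because the iminium ion of a 4-oxygenated salicylaldehyde is a weak electrophile and the migrating 1-arylvinyl group is 1,1-disubstituted and flanked by a 2-silyloxy group. Protodeboronation or polymerisation of 12 can then take over, and prolonged heating with amine can strip the silyl ether para to the aldehyde. Fallback (sets out from 5 and 10, returns at 15): a Nozaki–Hiyama–Kishi coupling of 10 with 5 (CrCl2, catalytic NiCl2, DMF, rt) forms the same C3–C4 bond without boron. It should give the racemic allylic alcohol 4-allyl-2-{2-[5-allyl-2,4-bis(TBSO)phenyl]-1-hydroxyprop-2-en-1-yl}-5-(TBSO)phenol F1. Heating F1 in toluene, if needed with a trace of a weak acid, dehydrates the ortho-hydroxybenzylic alcohol to the same ortho-quinone methide 14, which closes to 15.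

**Step 12.** What may go wrong: ionisation at the wrong oxirane carbon. C4 is also benzylic, and a cation there is stabilised by O1 and the 7-silyloxy group, both held coplanar by the ring. If C4–O breaks first, ring B migrates from C3 to C4 and the carbonyl ends up on C3. This competition is finely balanced and is the main uncertainty of the route. Erosion of the ee by Lewis-acid enolisation of the product is the second risk. Fallback (sets out from 16, returns at 17): the tendency to open at C4 is used instead of fought.
- Acid-promoted attack of DMSO at C4, followed by Et3N (Kornblum-type oxidative opening), should give the α-ketol (3S)-6,5'-diallyl-3-hydroxy-7,2',4'-tris(TBSO)isoflavan-4-one F2, with the carbonyl unambiguously on C4.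
- SmI2 in THF/MeOH at −78 °C removes the tertiary α-hydroxyl and gives racemic 6,5'-diallyl-7,2',4'-tris(TBSO)isoflavan-4-one F3.
- Asymmetric transfer hydrogenation with dynamic kinetic resolution (RuCl(p-cymene)[(S,S)-TsDPEN], HCO2H/Et3N) lets C3 equilibrate while one enantiomer is reduced faster. By analogy with simple aryl ketones it should give the cis alcohol (3S,4S)-6,5'-diallyl-7,2',4'-tris(TBSO)isoflavan-4-ol F4.
- Dess–Martin oxidation buffered with NaHCO3 (CH2Cl2, 0 °C) returns 17.

**Step 11.** What may go wrong: insufficient face selectivity on an alkene whose ring B is twisted by its ortho substituent, partial hydrolysis of aryl silyl ethers at pH 10.5, or opening of the very electron-rich epoxide during work-up. Fallback (sets out from 15, returns at 17): the configuration is set on the ketone instead of the alkene. Dimethyldioxirane (acetone, −20 °C) gives the racemic epoxide rac-6,5'-diallyl-7,2',4'-tris(TBSO)-3,4-epoxyisoflavan F5. Rearrangement as in step 12 gives the racemic ketone rac-6,5'-diallyl-7,2',4'-tris(TBSO)isoflavan-4-one F3. The dynamic transfer hydrogenation to the cis alcohol (3S,4S)-6,5'-diallyl-7,2',4'-tris(TBSO)isoflavan-4-ol F4 and the buffered Dess–Martin oxidation then lead to 17 as above.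

**Step 9.** What may go wrong: protodeboronation or oligomerisation of the 1-arylvinylboronic acid during oxidative hydrolysis, or incomplete cleavage of the hindered ester. Fallback (sets out from 11, returns at 12): transesterification with diethanolamine in ether should precipitate the dioxazaborocane 2-{1-[5-allyl-2,4-bis(TBSO)phenyl]vinyl}-1,3,6,2-dioxazaborocane F6, which is freed from pinacol by filtration. A brief two-phase hydrolysis with dilute aqueous acid then releases 12.

## Further compounds

F1 | step 10 | racemic 4-allyl-2-{2-[5-allyl-2,4-bis(TBSO)phenyl]-1-hydroxyprop-2-en-1-yl}-5-(TBSO)phenol | C=CCc1cc(C(O)C(=C)c2cc(CC=C)c(O[Si](C)(C)C(C)(C)C)cc2O[Si](C)(C)C(C)(C)C)c(O)cc1O[Si](C)(C)C(C)(C)C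
F2 | step 12 | (3S)-6,5'-diallyl-3-hydroxy-7,2',4'-tris(TBSO)isoflavan-4-one | C=CCc1cc2c(cc1O[Si](C)(C)C(C)(C)C)OC[C@@](O)(c1cc(CC=C)c(O[Si](C)(C)C(C)(C)C)cc1O[Si](C)(C)C(C)(C)C)C2=O
F3 | step 12 | racemic 6,5'-diallyl-7,2',4'-tris(TBSO)isoflavan-4-one | C=CCc1cc2c(cc1O[Si](C)(C)C(C)(C)C)OCC(c1cc(CC=C)c(O[Si](C)(C)C(C)(C)C)cc1O[Si](C)(C)C(C)(C)C)C2=O
F4 | step 12 | (3S,4S)-6,5'-diallyl-7,2',4'-tris(TBSO)isoflavan-4-ol (cis) | C=CCc1cc2c(cc1O[Si](C)(C)C(C)(C)C)OC[C@H](c1cc(CC=C)c(O[Si](C)(C)C(C)(C)C)cc1O[Si](C)(C)C(C)(C)C)[C@@H]2O
F5 | step 11 | racemic 6,5'-diallyl-7,2',4'-tris(TBSO)-3,4-epoxyisoflavan | C=CCc1cc2c(cc1O[Si](C)(C)C(C)(C)C)OCC3(c4cc(CC=C)c(O[Si](C)(C)C(C)(C)C)cc4O[Si](C)(C)C(C)(C)C)OC23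
F6 | step 9 | 2-{1-[5-allyl-2,4-bis(TBSO)phenyl]vinyl}-1,3,6,2-dioxazaborocane | C=C(B1OCCNCCO1)c1cc(CC=C)c(O[Si](C)(C)C(C)(C)C)cc1O[Si](C)(C)C(C)(C)C
A1 | alternative 1 | 1,2-bis[2-(3-methylbut-2-enyloxy)-4-(TBSO)phenyl]ethanone | CC(C)=CCOc1cc(O[Si](C)(C)C(C)(C)C)ccc1C(=O)Cc1ccc(O[Si](C)(C)C(C)(C)C)cc1OCC=C(C)C
A2 | alternative 1 | 2,2'-dihydroxy-5,5'-diprenyl-4,4'-bis(TBSO)deoxybenzoin | CC(C)=CCc1cc(C(=O)Cc2cc(CC=C(C)C)c(O[Si](C)(C)C(C)(C)C)cc2O)c(O)cc1O[Si](C)(C)C(C)(C)C
A3 | alternative 2 | 1-methoxy-7-methyl-1,3-bis(trimethylsilyloxy)octa-1,3,6-triene | COC(O[Si](C)(C)C)=CC(O[Si](C)(C)C)=CCC=C(C)C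
A4 | alternative 2 | 2-[2,4-bis(TBSO)-5-(3-methylbut-2-enyl)phenyl]pent-1-en-4-yn-3-one | C#CC(=O)C(=C)c1cc(CC=C(C)C)c(O[Si](C)(C)C(C)(C)C)cc1O[Si](C)(C)C(C)(C)C
A5 | alternative 2 | racemic 7-hydroxy-6-prenyl-3-[2,4-bis(TBSO)-5-prenylphenyl]chroman-4-one | CC(C)=CCc1cc2c(cc1O)OCC(c1cc(CC=C(C)C)c(O[Si](C)(C)C(C)(C)C)cc1O[Si](C)(C)C(C)(C)C)C2=O
A6 | alternative 3 | 2-bromo-4-(3-methylbut-2-enyl)-5-(triisopropylsilyloxy)phenol | CC(C)=CCc1cc(Br)c(O)cc1O[Si](C(C)C)(C(C)C)C(C)C
A7 | alternative 3 | 2-{1-[5-(3-methylbut-2-enyl)-2,4-bis(triisopropylsilyloxy)phenyl]vinyl}-4,4,5,5-tetramethyl-1,3,2-dioxaborolane | C=C(B1OC(C)(C)C(C)(C)O1)c1cc(CC=C(C)C)c(O[Si](C(C)C)(C(C)C)C(C)C)cc1O[Si](C(C)C)(C(C)C)C(C)C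
A8 | alternative 3 | racemic 6,5'-diprenyl-7,2',4'-tris(triisopropylsilyloxy)isoflavan-4-one | CC(C)=CCc1cc2c(cc1O[Si](C(C)C)(C(C)C)C(C)C)OCC(c1cc(CC=C(C)C)c(O[Si](C(C)C)(C(C)C)C(C)C)cc1O[Si](C(C)C)(C(C)C)C(C)C)C2=O
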